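**Retrosynthetic overview**

1. Mohangic acid F ⇒ one acidolysis of its tert-butyl ester / 9-O-triethylsilyl / N,N-di-Boc precursor ⇒ C13–C14 cut: catalytic direct aldol of a protected 4-aminoacetophenone with a C1–C13 aldehyde (sets C13).
2. C1–C13 aldehyde ⇒ C8–C9 cut: metal-free, IDPi-catalysed tris-vinylogous Mukaiyama aldol of a silyl tetraenyl ketene acetal with one formyl group of C2-symmetric (2R,4R)-2,4-dimethylpentanedial (sets C8 and C9 and brings in the whole trienoate; new reaction).
3. Dialdehyde ⇒ (2R,4R)-diol ⇒ penta-1,4-diene + Me3Al by twofold Zr-catalysed asymmetric carboalumination (sets C10 and C12, the first stereocentres).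
4. Silyl tetraenyl ketene acetal ⇒ tert-butyl (2E,4E,6Z)-nona-2,4,6-trienoate ⇒ (Z)-pent-2-en-1-ol + a C4 phosphonate.
5. No ring is formed at any stage; the only ring, the benzene ring, is bought in 4-aminoacetophenone.

Assumption: phosphonate 8 and the chiral catalysts are catalogue items, the target numbering (C1 acid to C15 ketone) is used for all intermediates, and in step 5 the enantiomer of the IDPi catalyst is chosen so that it gives Re-face attack on the formyl group.

**Route**

Step 1
Reactants: 1 penta-1,4-diene; 2 trimethylaluminium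
Product: 4 (2R,4R)-2,4-dimethylpentane-1,5-diol, via bis(dimethylalane) 3 (not isolated)
Conditions: Me3Al (3 equiv), (−)-bis(1-neomenthylindenyl)zirconium dichloride [(−)-(NMI)2ZrCl2, 5 mol%], methylaluminoxane (MeAlO)n (cat.), CH2Cl2, 0 → 23 °C; then O2, 0 °C; H2O work-up
Reagents that add atoms: dioxygen O=O
Why: Twofold Zr-catalysed asymmetric carboalumination (ZACA reaction) adds Me and Al across each terminal alkene with the chiral zirconocene choosing the alkene face (about 85–90% per alkene, R sense as for simple 1-alkenes), and O2 oxidises the C–Al bonds with retention, so statistical amplification makes the C2-symmetric (2R,4R) diol almost enantiopure and leaves the meso diol as the only notable stereoisomer, removed by chromatography here or as a diastereomer after step 5.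

Step 2
Reactants: 4 (2R,4R)-2,4-dimethylpentane-1,5-diol
Product: 6 (2R,4R)-2,4-dimethylpentanedial, via bis(alkoxysulfonium) dichloride 5 (not isolated)
Conditions: (COCl)2, DMSO, CH2Cl2, −78 °C; Et3N, −78 → 0 °C; aqueous wash, bulb-to-bulb distillation, used at once
Reagents that add atoms: none
Why: Swern oxidation activates both hydroxyl groups at −78 °C before base is added, which avoids lactol and lactone formation and does not epimerise the α-stereocentres, and the C2 axis makes the two formyl groups of 6 equivalent so that no differentiation step is needed.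

Step 3
Reactants: 7 (Z)-pent-2-en-1-ol; 8 tert-butyl (E)-4-(diethoxyphosphoryl)but-2-enoate
Product: 11 tert-butyl (2E,4E,6Z)-nona-2,4,6-trienoate, via (Z)-pent-2-enal 9 (not isolated), via lithiated phosphonate 10 (not isolated)
Conditions: Dess–Martin periodinane, pyridine, CH2Cl2, 0 °C; filter; then 8 + LiN(SiMe3)2, THF, −78 → −20 °C
Reagents that add atoms: none
Why: Buffered Dess–Martin oxidation gives the labile (Z)-enal without isomerisation and the vinylogous Horner–Wadsworth–Emmons reaction at low temperature forms the new C4=C5 alkene E-selectively while the Z-alkene is kept.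

Step 4
Reactants: 11 tert-butyl (2E,4E,6Z)-nona-2,4,6-trienoate
Product: 13 triethyl{[(3E,5E,7E)-1-(tert-butoxy)nona-1,3,5,7-tetraen-1-yl]oxy}silane, via lithium tetraenolate 12 (not isolated)
Conditions: LiN(iPr)2, DMPU, THF, −78 °C; then Et3SiCl, −78 → 0 °C; pentane extraction, used crude
Reagents that add atoms: chlorotriethylsilane CC[Si](Cl)(CC)CC
Why: Vinylogous deprotonation of the only acidic CH2 (C8) and O-silylation give the 1-siloxytetraene, and allylic 1,3-strain in the (6Z)-alkene forces the methyl group outward during deprotonation so that the new terminal alkene is (7E), as known for (Z)-enoates giving (E)-dienolates.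

Step 5
Reactants: 6 (2R,4R)-2,4-dimethylpentanedial; 13 triethyl{[(3E,5E,7E)-1-(tert-butoxy)nona-1,3,5,7-tetraen-1-yl]oxy}silane
Product: 14 tert-butyl (2E,4E,6E,8R,9S,10R,12R)-8,10,12-trimethyl-13-oxo-9-[(triethylsilyl)oxy]trideca-2,4,6-trienoate
Conditions: the appropriate enantiomer of IDPi (confined N-triflyl imidodiphosphorimidate Brønsted acid, 2 mol%), 6 (3 equiv), toluene, −78 → −60 °C; Et3N quench
Reagents that add atoms: none
Why: Proposed new method: a tris-vinylogous Mukaiyama aldol addition under silylium counteranion-directed catalysis, in which the IDPi acid is silylated by 13, the Et3Si+/IDPi− ion pair activates one of the two equivalent formyl groups of 6, and the 1-siloxytetraene attacks through its remote C8 terminus (largest HOMO coefficient, the only carbon reachable inside the catalyst pocket, and the attack that leaves a fully conjugated trienoate) in an open antiperiplanar transition state where the (7E)-methyl group avoids the silylated oxygen and the aldehyde chain avoids the polyene, which gives the 8,9-anti adduct with a (6E)-alkene from the s-trans diene, while the catalyst directs Re-face attack at C9 in the same sense as Felkin–Anh control from C10 (9,10-syn) and silyl transfer puts Et3Si on the new oxygen so that no lactol forms and the second formyl group survives with 6 in threefold excess (no by-product); the closest known reactions are the disulfonimide-catalysed vinylogous and bis-vinylogous Mukaiyama aldol additions of crotonate- and sorbate-derived silyl polyenolates, IDPi-catalysed Mukaiyama aldol additions of simple enolsilanes to aliphatic aldehydes, and anti-selective vinylogous Mukaiyama aldol additions of γ-methyl silyl dienolates, none of which has been shown for a four-alkene donor with a substituted terminus or for an α-chiral aliphatic dialdehyde.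

Step 6
Reactants: 15 1-(4-aminophenyl)ethan-1-one
Product: 16 tert-butyl N-(4-acetylphenyl)-N-(tert-butoxycarbonyl)carbamate
Conditions: Boc2O (2.5 equiv), DMAP (0.1 equiv), THF, 60 °C
Reagents that add atoms: di-tert-butyl dicarbonate CC(C)(C)OC(=O)OC(=O)OC(C)(C)C
Why: DMAP-catalysed double acylation of the electron-poor aniline gives the imidodicarbonate, which has no acidic N–H to quench the basic catalyst of step 7 and is removed by the same acid as the ester and silyl groups.

Step 7
Reactants: 14 tert-butyl (2E,4E,6E,8R,9S,10R,12R)-8,10,12-trimethyl-13-oxo-9-[(triethylsilyl)oxy]trideca-2,4,6-trienoate; 16 tert-butyl N-(4-acetylphenyl)-N-(tert-butoxycarbonyl)carbamate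
Product: 17 tert-butyl (2E,4E,6E,8R,9S,10R,12R,13R)-15-{4-[bis(tert-butoxycarbonyl)amino]phenyl}-13-hydroxy-8,10,12-trimethyl-15-oxo-9-[(triethylsilyl)oxy]pentadeca-2,4,6-trienoate
Conditions: (S,S)-ProPhenol (10 mol%), Et2Zn (20 mol%), Ph3P=S (15 mol%), 4 Å MS, 16 (3 equiv), THF, −5 → 5 °C
Reagents that add atoms: none
Why: Trost direct aldol reaction, in which the catalyst formed from Et2Zn and (S,S)-ProPhenol enolises the aryl methyl ketone and delivers it to the Re face of the α-branched aldehyde (the (S,S)-ligand gives (R)-aldols with α-branched aldehydes), so C13 is set as R under catalyst control matched with Felkin–Anh preference (12,13-syn), and the addition forms no by-product.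

Step 8
Reactants: 17 tert-butyl (2E,4E,6E,8R,9S,10R,12R,13R)-15-{4-[bis(tert-butoxycarbonyl)amino]phenyl}-13-hydroxy-8,10,12-trimethyl-15-oxo-9-[(triethylsilyl)oxy]pentadeca-2,4,6-trienoate
Product: 18 mohangic acid F
Conditions: CF3CO2H/CH2Cl2 (1:3), anisole, H2O (5 equiv), 0 °C → rt; pH 6 buffer; reverse-phase chromatography
Reagents that add atoms: none
Why: Acidolysis removes both N-Boc groups and the tert-butyl ester by loss of 2-methylpropene (and CO2) and hydrolyses the triethylsilyl ether in one operation without touching any stereocentre, and the short cold reaction spares the β-hydroxy ketone and the trienoic acid.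

**Compound list**

1 | penta-1,4-diene | C=CCC=C | starting material
2 | trimethylaluminium | C[Al](C)C | starting material
3 | [(2R,4R)-2,4-dimethylpentane-1,5-diyl]bis(dimethylalane) | C[Al](C)C[C@H](C)C[C@@H](C)C[Al](C)C | intermediate
4 | (2R,4R)-2,4-dimethylpentane-1,5-diol | OC[C@H](C)C[C@@H](C)CO | intermediate
5 | {[(2R,4R)-2,4-dimethylpentane-1,5-diyl]bis(oxy)}bis(dimethylsulfonium) dichloride | C[S+](C)OC[C@H](C)C[C@@H](C)CO[S+](C)C.[Cl-].[Cl-] | intermediate
6 | (2R,4R)-2,4-dimethylpentanedial | O=C[C@H](C)C[C@@H](C)C=O | intermediate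
7 | (Z)-pent-2-en-1-ol | CC/C=C\CO | starting material
8 | tert-butyl (E)-4-(diethoxyphosphoryl)but-2-enoate | CCOP(=O)(C/C=C/C(=O)OC(C)(C)C)OCC | starting material
9 | (Z)-pent-2-enal | CC/C=C\C=O | intermediate
10 | lithium salt of the carbanion of phosphonate 8 | CCOP(=O)([CH-]/C=C/C(=O)OC(C)(C)C)OCC.[Li+] | intermediate
11 | tert-butyl (2E,4E,6Z)-nona-2,4,6-trienoate | CC/C=C\C=C\C=C\C(=O)OC(C)(C)C | intermediate
12 | lithium (3E,5E,7E)-1-(tert-butoxy)nona-1,3,5,7-tetraen-1-olate | C/C=C/C=C/C=C/C=C([O-])OC(C)(C)C.[Li+] | intermediate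
13 | triethyl{[(3E,5E,7E)-1-(tert-butoxy)nona-1,3,5,7-tetraen-1-yl]oxy}silane (1E/1Z mixture) | C/C=C/C=C/C=C/C=C(OC(C)(C)C)O[Si](CC)(CC)CC | intermediate
14 | tert-butyl (2E,4E,6E,8R,9S,10R,12R)-8,10,12-trimethyl-13-oxo-9-[(triethylsilyl)oxy]trideca-2,4,6-trienoate | C[C@H](/C=C/C=C/C=C/C(=O)OC(C)(C)C)[C@@H](O[Si](CC)(CC)CC)[C@H](C)C[C@@H](C)C=O | intermediate
15 | 1-(4-aminophenyl)ethan-1-one (4-aminoacetophenone) | CC(=O)c1ccc(N)cc1 | starting material
16 | tert-butyl N-(4-acetylphenyl)-N-(tert-butoxycarbonyl)carbamate | CC(=O)c1ccc(N(C(=O)OC(C)(C)C)C(=O)OC(C)(C)C)cc1 | intermediate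
17 | tert-butyl (2E,4E,6E,8R,9S,10R,12R,13R)-15-{4-[bis(tert-butoxycarbonyl)amino]phenyl}-13-hydroxy-8,10,12-trimethyl-15-oxo-9-[(triethylsilyl)oxy]pentadeca-2,4,6-trienoate | C[C@H](/C=C/C=C/C=C/C(=O)OC(C)(C)C)[C@@H](O[Si](CC)(CC)CC)[C@H](C)C[C@@H](C)[C@H](O)CC(=O)c1ccc(N(C(=O)OC(C)(C)C)C(=O)OC(C)(C)C)cc1 | intermediate
18 | mohangic acid F, (2E,4E,6E,8R,9S,10R,12R,13R)-15-(4-aminophenyl)-9,13-dihydroxy-8,10,12-trimethyl-15-oxopentadeca-2,4,6-trienoic acid | C[C@H](/C=C/C=C/C=C/C(=O)O)[C@@H](O)[C@H](C)C[C@@H](C)[C@H](O)CC(=O)c1ccc(N)cc1 | target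

**Step count and risks**

Total steps: 8. Longest linear sequence: 5 steps (1 → 2 → 5 → 7 → 8; the branch 3 → 4 → 5 → 7 → 8 is equally long).

Step 5 (the new reaction, highest risk). It may give attack at an inner carbon of the tetraene, a poor anti/syn ratio, double addition, or cyclisation of the silyloxy aldehyde onto the second activated formyl group. The fallback uses known reactions only, sets out from 6 and 16, and comes back to the route at 18.
- The direct aldol of step 7 [(S,S)-ProPhenol, Et2Zn, Ph3P=S, THF, 5 °C] is run first on dialdehyde 6. The aldolate closes onto the second formyl group, which stops double addition and gives the δ-lactol tert-butyl N-(tert-butoxycarbonyl)-N-(4-{2-[(2R,3R,5R)-6-hydroxy-3,5-dimethyloxan-2-yl]acetyl}phenyl)carbamate F1.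
- Brown (E)-crotylboration of the open form of the lactol with B-(E)-crotyldiisopinocampheylborane made from (+)-B-methoxydiisopinocampheylborane (2.2 equiv, THF/Et2O, −78 °C, ethanolamine work-up) sets C8 and C9 (anti, Re face, matched with Felkin–Anh control). It gives tert-butyl N-(tert-butoxycarbonyl)-N-{4-[(3R,4R,6R,7S,8R)-3,7-dihydroxy-4,6,8-trimethyldec-9-enoyl]phenyl}carbamate F2.
- Cross-metathesis with (E)-but-2-enal (second-generation Hoveyda–Grubbs catalyst [RuCl2(=CH-C6H4-2-OiPr)(H2IMes)], CH2Cl2, 40 °C) gives tert-butyl N-(tert-butoxycarbonyl)-N-{4-[(3R,4R,6R,7S,8R,9E)-3,7-dihydroxy-4,6,8-trimethyl-11-oxoundec-9-enoyl]phenyl}carbamate F3.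
- Horner–Wadsworth–Emmons olefination with lithiated phosphonate 10 (3 equiv, THF, −78 °C) gives tert-butyl (2E,4E,6E,8R,9S,10R,12R,13R)-15-{4-[bis(tert-butoxycarbonyl)amino]phenyl}-9,13-dihydroxy-8,10,12-trimethyl-15-oxopentadeca-2,4,6-trienoate F4. This is 17 without its silyl group and is converted into 18 under the conditions of step 8.

Step 7. The direct aldol may stall on the hindered aldehyde, lose water to the enone, or epimerise C12. The fallback sets out from 16 and 14 and comes back at 17. Ketone 16 is converted (Me3SiOTf, Et3N, CH2Cl2, 0 °C) into tert-butyl N-(tert-butoxycarbonyl)-N-{4-[1-(trimethylsilyloxy)ethenyl]phenyl}carbamate F5. F5 is then added to 14 in a BF3·OEt2-mediated Mukaiyama aldol reaction (CH2Cl2, −78 °C) under Felkin–Anh substrate control (12,13-syn). Selectivity is lower than under catalyst control, so the C13 epimer is removed by chromatography; aqueous work-up gives 17.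

Step 8. Trifluoroacetic acid may dehydrate the β-hydroxy ketone, isomerise the triene, or let tert-butyl cations alkylate the aniline. The fallback sets out from 17 and comes back at 18, and separates the two events under buffered conditions. First Me3SiOTf/2,6-lutidine (CH2Cl2, 0 °C; then MeOH and pH 5 citrate) cleaves both Boc groups and the tert-butyl ester by silyl transfer and gives (2E,4E,6E,8R,9S,10R,12R,13R)-15-(4-aminophenyl)-13-hydroxy-8,10,12-trimethyl-15-oxo-9-[(triethylsilyl)oxy]pentadeca-2,4,6-trienoic acid F6. Then HF·pyridine in THF/pyridine at 0 °C removes the triethylsilyl ether and gives 18.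

Further compounds
F1 | step 5 | tert-butyl N-(tert-butoxycarbonyl)-N-(4-{2-[(2R,3R,5R)-6-hydroxy-3,5-dimethyloxan-2-yl]acetyl}phenyl)carbamate (anomer mixture) | OC1[C@H](C)C[C@@H](C)[C@@H](CC(=O)c2ccc(N(C(=O)OC(C)(C)C)C(=O)OC(C)(C)C)cc2)O1
F2 | step 5 | tert-butyl N-(tert-butoxycarbonyl)-N-{4-[(3R,4R,6R,7S,8R)-3,7-dihydroxy-4,6,8-trimethyldec-9-enoyl]phenyl}carbamate | C[C@H](C=C)[C@@H](O)[C@H](C)C[C@@H](C)[C@H](O)CC(=O)c1ccc(N(C(=O)OC(C)(C)C)C(=O)OC(C)(C)C)cc1
F3 | step 5 | tert-butyl N-(tert-butoxycarbonyl)-N-{4-[(3R,4R,6R,7S,8R,9E)-3,7-dihydroxy-4,6,8-trimethyl-11-oxoundec-9-enoyl]phenyl}carbamate | C[C@H](/C=C/C=O)[C@@H](O)[C@H](C)C[C@@H](C)[C@H](O)CC(=O)c1ccc(N(C(=O)OC(C)(C)C)C(=O)OC(C)(C)C)cc1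
F4 | step 5 | tert-butyl (2E,4E,6E,8R,9S,10R,12R,13R)-15-{4-[bis(tert-butoxycarbonyl)amino]phenyl}-9,13-dihydroxy-8,10,12-trimethyl-15-oxopentadeca-2,4,6-trienoate | C[C@H](/C=C/C=C/C=C/C(=O)OC(C)(C)C)[C@@H](O)[C@H](C)C[C@@H](C)[C@H](O)CC(=O)c1ccc(N(C(=O)OC(C)(C)C)C(=O)OC(C)(C)C)cc1
F5 | step 7 | tert-butyl N-(tert-butoxycarbonyl)-N-{4-[1-(trimethylsilyloxy)ethenyl]phenyl}carbamate | C=C(O[Si](C)(C)C)c1ccc(N(C(=O)OC(C)(C)C)C(=O)OC(C)(C)C)cc1
F6 | step 8 | (2E,4E,6E,8R,9S,10R,12R,13R)-15-(4-aminophenyl)-13-hydroxy-8,10,12-trimethyl-15-oxo-9-[(triethylsilyl)oxy]pentadeca-2,4,6-trienoic acid | C[C@H](/C=C/C=C/C=C/C(=O)O)[C@@H](O[Si](CC)(CC)CC)[C@H](C)C[C@@H](C)[C@H](O)CC(=O)c1ccc(N)cc1
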